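**Assumption:** The target has no stereocentres, so "single enantiomer" is moot. The only stereo-element is the (E)-enone, which the Claisen–Schmidt condensation sets thermodynamically.

**Structure check.** The target is a 2',6'-dihydroxy-4'-methoxy-3'-prenylchalcone with a 4-hydroxyphenyl B-ring. The ring reads C1'(C=O), C2'(OH), C3'(prenyl), C4'(OMe), C5'(H), C6'(OH). Formula C21H22O5.

## Retrosynthetic overview
1. The (E)-enone disconnects by Claisen–Schmidt into a prenylated acetophenone (3) and a B-ring aldehyde (5, 4-hydroxybenzaldehyde protected as its MOM ether).
2. Acetophenone 3 comes from commercially available 2',6'-dihydroxy-4'-methoxyacetophenone (1), which is symmetric, so C3' and C5' are equivalent and regiochemistry is not an issue.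
3. The only problems at this stage are mono- versus di-alkylation and C- versus O-alkylation. A new boron-templated C-prenylation solves both (Step 1).
4. The only rings are the two aromatic rings, which are present in the starting materials.

## Route

**Step 1**
Reactants: 1 (2',6'-dihydroxy-4'-methoxyacetophenone); 2 (prenyl bromide, 1-bromo-3-methylbut-2-ene)
Product: 3, 1-[2,6-dihydroxy-4-methoxy-3-(3-methylbut-2-en-1-yl)phenyl]ethan-1-one
Conditions: Ph2BOH (1.0 equiv), PhMe, 4 Å MS, 80 °C, 2 h; then 2 (1.0 equiv), i-Pr2NEt (1.0 equiv), MeCN, 40 °C, 24 h; then H2NCH2CH2OH (3 equiv), rt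
Reagents that add atoms: prenyl bromide, CC(C)=CCBr. Ph2BOH, i-Pr2NEt and ethanolamine leave no atoms in the product.
Why: Proposed new method: diphenylborinic acid condenses with the 2'-OH and the ketone to give a six-membered O,O-BPh2 chelate. The chelate makes the remaining 6'-OH acidic enough to be deprotonated by exactly one equivalent of amine, and the borane-activated acyl group delocalises the resulting phenoxide charge onto the ring carbons (C3'/C5') and away from O6'. This favours SN2 C-prenylation over O-prenylation, much as enolate-type C-alkylation works on phloroglucinols. The monoprenylated chelate is less acidic than the starting chelate, so the base is not consumed a second time and dialkylation is suppressed. Ethanolamine then strips the boron as Ph2B(OCH2CH2NH2). The closest known reactions are BF2/BPh2-chelate activation of 2-acylphenols and 1,3-dicarbonyls, borinic-acid-templated site-selective alkylation of polyols, and the Ecke–Kolka metal-phenoxide ortho-alkylation. Applying this to a 2,6-dihydroxyaryl ketone with a prenyl electrophile is the new part, and no stereocentre is involved.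

**Step 2**
Reactants: 4 (4-hydroxybenzaldehyde)
Product: 5, 4-(methoxymethoxy)benzaldehyde
Conditions: MOMCl (1.5 equiv), i-Pr2NEt (2 equiv), CH2Cl2, 0 °C → rt, 4 h
Reagents that add atoms: MOMCl, COCCl
Why: Standard phenol O-alkylation (MOM protection). It masks the acidic B-ring phenol so it does not deactivate the aldehyde in the basic aldol step.

**Step 3**
Reactants: 3 (prenylated acetophenone); 5 (4-MOM-oxybenzaldehyde)
Product: 6, (E)-1-[2,6-dihydroxy-4-methoxy-3-(3-methylbut-2-enyl)phenyl]-3-[4-(methoxymethoxy)phenyl]prop-2-en-1-one
Conditions: KOH (50% aq., ~6 equiv), EtOH, 0 °C → rt, 48 h; then 1 M HCl to pH ~4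
Reagents that add atoms: none (the aldehyde is the reactant)
Why: Base-mediated Claisen–Schmidt aldol condensation. The 2',6'-dihydroxy ketone works as its phenoxide/enolate, as in cardamonin-type syntheses. Dehydration gives the thermodynamically favoured (E)-enone. The prenyl alkene and MOM ether survive, and the cold, quick acidic quench limits flavanone cyclisation.

**Step 4**
Reactants: 6
Product: 7, xanthogalenol
Conditions: 3 M HCl, MeOH/THF (1:1), 25 °C, 8–12 h
Reagents that add atoms: none
Why: Acid-catalysed hydrolysis of the aryl MOM acetal. The conditions are mild enough that the prenyl alkene, the (E)-enone and the chelated phenols are untouched (as in MOM removal during xanthohumol syntheses). There is no stereocentre to scramble, and the E geometry is retained.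

**Final checks.** Atom balance: 1 (C9H10O4) + C5H8 gives 3 (C14H18O4). 3 + 5 (C9H10O3) − H2O gives 6 (C23H26O6). Removing the MOM group (−C2H4O) gives 7 (C21H22O5), which matches the target SMILES: ring substituents, prenyl next to OMe and OH, and (E)-olefin.

## Compound list
1 | 2',6'-dihydroxy-4'-methoxyacetophenone | CC(=O)c1c(O)cc(OC)cc1O | starting material
2 | prenyl bromide | CC(C)=CCBr | starting material
3 | 1-[2,6-dihydroxy-4-methoxy-3-prenylphenyl]ethanone | CC(=O)c1c(O)c(CC=C(C)C)c(OC)cc1O | intermediate
4 | 4-hydroxybenzaldehyde | O=Cc1ccc(O)cc1 | starting material
5 | 4-(methoxymethoxy)benzaldehyde | COCOc1ccc(C=O)cc1 | intermediate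
6 | (E)-MOM-protected chalcone | COCOc1ccc(cc1)/C=C/C(=O)c1c(O)c(CC=C(C)C)c(OC)cc1O | intermediate
7 | xanthogalenol | COc1cc(O)c(C(=O)/C=C/c2ccc(O)cc2)c(O)c1CC=C(C)C | target

## Step count
- Total steps: 4.
- Longest linear sequence: 3 (1 → 3 → 6 → 7).

## Three steps most likely to fail
1. **Step 1 (proposed new boron-templated C-prenylation).** Risks are O-prenylation, dialkylation, or chromane formation from the prenyl cation.
   Fallback (known chemistry): mono-O-allylate 1 (allyl bromide, K2CO3 (1 equiv), acetone), do a thermal Claisen rearrangement (PhNEt2, 200 °C) to the 3-allyl ketone, then cross-metathesis with 2-methylbut-2-ene (Hoveyda–Grubbs II) to install the prenyl group.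
2. **Step 3 (Claisen–Schmidt on the free 2',6'-diphenol).** Risks are a low-yielding aldol or cyclisation to the flavanone.
   Fallback: protect both phenols of 3 as bis-MOM ethers (MOMCl, NaH, THF), run the aldol with NaOH/EtOH, and remove all three MOM groups together in Step 4.
3. **Step 4 (acidic MOM removal).** Risks are prenyl-phenol cyclisation to a chromane or flavanone formation.
   Fallback: use 4-allyloxybenzaldehyde as the B-ring partner in place of 5, and deprotect under neutral conditions with Pd(PPh3)4, K2CO3, MeOH.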